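## Retrosynthetic overview

1. Ring C is made last. The isoflavan is cut at C4–C4a while ring B is moved back from C3 to C4, which gives an open-chain (R)-1-aryloxy-3-arylpropan-2-ol. In the forward direction its triflate forms a phenonium ion (1,2-aryl shift, inversion at C3), and ring A closes this ion.
2. C2–C3–C4 and the stereocentre come from (R)-epichlorohydrin. An aryl-metal epoxide opening makes the C4–ring B bond, and phenoxide alkylation makes C2–O1.
3. The ring A phenol comes from cyclohexane-1,3-dione and prenyl bromide by C-alkylation, O-methylation, silylative aromatisation and C–H borylation/oxidation (this last step installs O1).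
4. Rings D and B come from cyclohexane-1,3-dione and 3-methylbut-2-enal by a formal [3+3] annulation, the same silylative aromatisation and metalation at C8.
5. Ring order: D, then B (aromatised), with A (aromatised) made in parallel, and C last. Both TIPS groups are removed in the final step.

Assumption: an intermediate carried on crude in a telescoped operation does not count as a separate step, and (R)-epichlorohydrin is bought in at least 99% ee.

## Route

Step 1
Reactants: 1 cyclohexane-1,3-dione; 2 1-bromo-3-methylbut-2-ene (prenyl bromide)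
Product: 3 2-(3-methylbut-2-en-1-yl)cyclohexane-1,3-dione
Conditions: KOH (1 equiv), H2O, 0 °C to rt (1.5 equiv of 1)
Reagents that add atoms: none
Why: SN2 C-alkylation of the ambident 1,3-dione enolate, which in water (oxygen tied up by hydrogen bonds) reacts at carbon with the soft allylic bromide, while the excess of 1 limits double alkylation.

Step 2
Reactants: 3 2-(3-methylbut-2-en-1-yl)cyclohexane-1,3-dione
Product: 4 3-methoxy-2-(3-methylbut-2-en-1-yl)cyclohex-2-en-1-one
Conditions: Me2SO4, K2CO3, acetone, reflux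
Reagents that add atoms: dimethyl sulfate COS(=O)(=O)OC
Why: O-alkylation of a vinylogous acid by a hard electrophile (Williamson type); because 3 is symmetric, one methylation distinguishes the two oxygens with no statistical loss, and basic conditions keep the enol from adding to the prenyl double bond.

Step 3
Reactants: 4 3-methoxy-2-(3-methylbut-2-en-1-yl)cyclohex-2-en-1-one
Product: 7 triisopropyl[3-methoxy-2-(3-methylbut-2-en-1-yl)phenoxy]silane, via lithium dienolate 5 (not isolated), via TIPS dienol ether 6 (not isolated)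
Conditions: LDA, THF, −78 °C; TIPSOTf, −78 to 0 °C; pentane/aq NaHCO3 wash, crude 6; DDQ (1.05 equiv), toluene, 0 °C
Reagents that add atoms: triisopropylsilyl triflate CC(C)[Si](C(C)C)(C(C)C)OS(=O)(=O)C(F)(F)F
Why: Kinetic alpha-prime deprotonation of a vinylogous ester (Stork–Danheiser enolate), O-silylation and DDQ dehydrogenation, in which hydride loss from a ring CH2 gives an oxygen-stabilised arenium ion that loses a proton much faster than silicon, so the aryl TIPS ether forms directly and well before DDQ attacks the prenyl group.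

Step 4
Reactants: 7 triisopropyl[3-methoxy-2-(3-methylbut-2-en-1-yl)phenoxy]silane
Product: 9 3-methoxy-4-(3-methylbut-2-en-1-yl)-5-(triisopropylsilyloxy)phenol, via aryl pinacol boronate 8 (not isolated)
Conditions: [Ir(OMe)(cod)]2 (1.5 mol %), dtbpy (3 mol %), B2pin2 (1.0 equiv), MTBE, 60 °C; then NaBO3·4H2O, THF/H2O, rt
Reagents that add atoms: bis(pinacolato)diboron CC1(C)OB(OC1(C)C)B2OC(C)(C)C(C)(C)O2 (boron of 8 only); sodium perborate [Na+].[O-]OB=O (phenol oxygen of 9)
Why: Sterically controlled iridium-catalysed aromatic C–H borylation followed by boronate oxidation; the only ring C–H without an ortho neighbour is the one para to the prenyl group, the trisubstituted alkene is too hindered to insert into Ir–B or Ir–H, and perborate converts C–B into C–OH without touching the alkene or the silyl ether.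

Step 5
Reactants: 1 cyclohexane-1,3-dione; 10 3-methylbut-2-enal
Product: 12 2,2-dimethyl-7,8-dihydro-2H-chromen-5(6H)-one, via Knoevenagel oxatriene 11 (not isolated)
Conditions: ethylenediammonium diacetate (10 mol %), MeOH, rt
Reagents that add atoms: none
Why: Knoevenagel condensation followed by oxa-6π electrocyclisation of the 1-oxatriene (formal [3+3]); C2 of the dione becomes C4a, so ring D is fused between the two oxygens with no regiochemical choice.

Step 6
Reactants: 12 2,2-dimethyl-7,8-dihydro-2H-chromen-5(6H)-one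
Product: 15 [(2,2-dimethyl-2H-chromen-5-yl)oxy]triisopropylsilane, via lithium dienolate 13 (not isolated), via TIPS dienol ether 14 (not isolated)
Conditions: LDA, THF, −78 °C; TIPSOTf, −78 to 0 °C; pentane/aq NaHCO3 wash, crude 14; DDQ (1.05 equiv), toluene, 0 °C
Reagents that add atoms: triisopropylsilyl triflate CC(C)[Si](C(C)C)(C(C)C)OS(=O)(=O)C(F)(F)F
Why: The same enolate silylation and DDQ dehydrogenation as in step 3, and 2,2-dimethylchromenes are themselves inert to DDQ, so only the dihydroarene is oxidised.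

Step 7
Reactants: 15 [(2,2-dimethyl-2H-chromen-5-yl)oxy]triisopropylsilane; 16 (R)-epichlorohydrin
Product: 19 (R)-1-chloro-3-[2,2-dimethyl-5-(triisopropylsilyloxy)-2H-chromen-8-yl]propan-2-ol, via aryllithium 17 (not isolated), via arylmagnesium bromide 18 (not isolated)
Conditions: s-BuLi, TMEDA, Et2O, −78 to −20 °C; MgBr2·OEt2, −20 °C; CuBr·SMe2 (10 mol %), 16, THF, −40 to 0 °C
Reagents that add atoms: none
Why: Directed ortho-metalation followed by copper-catalysed Grignard opening of an epoxide; the pyran oxygen is the only directing group with an open ortho C–H (TIPS shields C6 and does not bind lithium), the aryl copper species attacks the unsubstituted epoxide carbon faster than C–Cl, and the stereocentre of 16 is not touched, so 19 is (R).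

Step 8
Reactants: 19 (R)-1-chloro-3-[2,2-dimethyl-5-(triisopropylsilyloxy)-2H-chromen-8-yl]propan-2-ol; 9 3-methoxy-4-(3-methylbut-2-en-1-yl)-5-(triisopropylsilyloxy)phenol
Product: 21 (R)-1-[2,2-dimethyl-5-(triisopropylsilyloxy)-2H-chromen-8-yl]-3-[3-methoxy-4-(3-methylbut-2-en-1-yl)-5-(triisopropylsilyloxy)phenoxy]propan-2-ol, via epoxide 20 (not isolated)
Conditions: K2CO3 (2.5 equiv), MeCN, 70 °C
Reagents that add atoms: none
Why: Chlorohydrin-to-epoxide closure and SN2 opening by the phenoxide at the terminal carbon (Williamson-type etherification); direct displacement of chloride would give the same compound, and no bond to the carbinol carbon is broken, so (R) is kept.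

Step 9
Reactants: 21 (R)-1-[2,2-dimethyl-5-(triisopropylsilyloxy)-2H-chromen-8-yl]-3-[3-methoxy-4-(3-methylbut-2-en-1-yl)-5-(triisopropylsilyloxy)phenoxy]propan-2-ol
Product: 24 (3R)-3-[2,2-dimethyl-5-(triisopropylsilyloxy)-2H-chromen-8-yl]-5-methoxy-6-(3-methylbut-2-en-1-yl)-7-(triisopropylsilyloxy)chromane, via secondary triflate 22 (not isolated), via phenonium triflate 23 (not isolated)
Conditions: Tf2O (1.1 equiv), 2,6-di-tert-butyl-4-methylpyridine (3 equiv), CH2Cl2, −78 to 0 °C
Reagents that add atoms: trifluoromethanesulfonic anhydride O=S(=O)(OS(=O)(=O)C(F)(F)F)C(F)(F)F (atoms in 22 and 23 only, none in 24)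
Why: Proposed new method: stereospecific phenonium-relay cycloalkylation, in which triflate 22, slow to ionise unaided because of its β-aryloxy group, is displaced from the rear by the ipso carbon of electron-rich ring B (para OTIPS, ortho O-alkyl; Ar1-3 participation), inverting C3 and giving the spiro[2.5]octadienyl cation 23; trioxygenated ring A then opens the cyclopropane at its unsubstituted CH2 through the easy six-membered (Ar2-6, 6-endo) closure rather than the strained five-membered closure at C3, so ring B ends one carbon over (net 1,2-aryl shift C4 to C3), C4–C4a and ring C are formed, and (R)-21 maps onto (3R)-24; attack at C4a rather than C8 is expected because the TIPS group, pushed towards C8 by the neighbouring prenyl group, shields that site, and the hindered pyridine takes up all the acid so the prenyl and chromene alkenes survive; the closest known reaction types are the retentive solvolysis of 1-aryl-2-propyl sulfonates through phenonium ions and the 6-endo epoxide–arene cyclisation of aryl glycidyl ethers to chroman-3-ols, whereas capture of a non-racemic phenonium ion by a tethered arene to build a 3-arylchromane has not been shown.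

Step 10
Reactants: 24 (3R)-3-[2,2-dimethyl-5-(triisopropylsilyloxy)-2H-chromen-8-yl]-5-methoxy-6-(3-methylbut-2-en-1-yl)-7-(triisopropylsilyloxy)chromane
Product: 25 (3R)-3-(5-hydroxy-2,2-dimethyl-2H-chromen-8-yl)-5-methoxy-6-(3-methylbut-2-en-1-yl)chroman-7-ol (target)
Conditions: TBAF/AcOH (1:1, 2.5 equiv), THF, 0 °C to rt
Reagents that add atoms: none
Why: Fluoride-induced cleavage of both aryl silyl ethers, driven by the Si–F bond; the AcOH buffer protects the electron-rich phenoxides from air oxidation, and C3 carries no acidic hydrogen, so its configuration is not scrambled.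

## Compound list

1 | cyclohexane-1,3-dione | O=C1CCCC(=O)C1 | starting material
2 | 1-bromo-3-methylbut-2-ene (prenyl bromide) | CC(C)=CCBr | starting material
3 | 2-(3-methylbut-2-en-1-yl)cyclohexane-1,3-dione | CC(C)=CCC1C(=O)CCCC1=O | intermediate
4 | 3-methoxy-2-(3-methylbut-2-en-1-yl)cyclohex-2-en-1-one | COC1=C(CC=C(C)C)C(=O)CCC1 | intermediate
5 | lithium 5-methoxy-6-(3-methylbut-2-en-1-yl)cyclohexa-1,5-dien-1-olate (kinetic dienolate of 4) | [Li+].[O-]C1=CCCC(OC)=C1CC=C(C)C | intermediate
6 | triisopropyl{[5-methoxy-6-(3-methylbut-2-en-1-yl)cyclohexa-1,5-dien-1-yl]oxy}silane | CC(C)[Si](C(C)C)(C(C)C)OC1=CCCC(OC)=C1CC=C(C)C | intermediate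
7 | triisopropyl[3-methoxy-2-(3-methylbut-2-en-1-yl)phenoxy]silane | COc1cccc(O[Si](C(C)C)(C(C)C)C(C)C)c1CC=C(C)C | intermediate
8 | 2-[3-methoxy-4-(3-methylbut-2-en-1-yl)-5-(triisopropylsilyloxy)phenyl]-4,4,5,5-tetramethyl-1,3,2-dioxaborolane | COc1cc(B2OC(C)(C)C(C)(C)O2)cc(O[Si](C(C)C)(C(C)C)C(C)C)c1CC=C(C)C | intermediate
9 | 3-methoxy-4-(3-methylbut-2-en-1-yl)-5-(triisopropylsilyloxy)phenol | COc1cc(O)cc(O[Si](C(C)C)(C(C)C)C(C)C)c1CC=C(C)C | intermediate
10 | 3-methylbut-2-enal | CC(C)=CC=O | starting material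
11 | 2-(3-methylbut-2-en-1-ylidene)cyclohexane-1,3-dione | CC(C)=CC=C1C(=O)CCCC1=O | intermediate
12 | 2,2-dimethyl-7,8-dihydro-2H-chromen-5(6H)-one | CC1(C)C=CC2=C(CCCC2=O)O1 | intermediate
13 | lithium 2,2-dimethyl-7,8-dihydro-2H-chromen-5-olate | [Li+].[O-]C1=CCCC2=C1C=CC(C)(C)O2 | intermediate
14 | [(2,2-dimethyl-7,8-dihydro-2H-chromen-5-yl)oxy]triisopropylsilane | CC(C)[Si](C(C)C)(C(C)C)OC1=CCCC2=C1C=CC(C)(C)O2 | intermediate
15 | [(2,2-dimethyl-2H-chromen-5-yl)oxy]triisopropylsilane | CC1(C)C=Cc2c(O[Si](C(C)C)(C(C)C)C(C)C)cccc2O1 | intermediate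
16 | (R)-epichlorohydrin, (R)-2-(chloromethyl)oxirane | ClC[C@H]1CO1 | starting material
17 | [2,2-dimethyl-5-(triisopropylsilyloxy)-2H-chromen-8-yl]lithium | [Li]c1ccc(O[Si](C(C)C)(C(C)C)C(C)C)c2C=CC(C)(C)Oc12 | intermediate
18 | [2,2-dimethyl-5-(triisopropylsilyloxy)-2H-chromen-8-yl]magnesium bromide | Br[Mg]c1ccc(O[Si](C(C)C)(C(C)C)C(C)C)c2C=CC(C)(C)Oc12 | intermediate
19 | (R)-1-chloro-3-[2,2-dimethyl-5-(triisopropylsilyloxy)-2H-chromen-8-yl]propan-2-ol | ClC[C@H](O)Cc1ccc(O[Si](C(C)C)(C(C)C)C(C)C)c2C=CC(C)(C)Oc12 | intermediate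
20 | (R)-2-{[2,2-dimethyl-5-(triisopropylsilyloxy)-2H-chromen-8-yl]methyl}oxirane | C3[C@H](O3)Cc1ccc(O[Si](C(C)C)(C(C)C)C(C)C)c2C=CC(C)(C)Oc12 | intermediate
21 | (R)-1-[2,2-dimethyl-5-(triisopropylsilyloxy)-2H-chromen-8-yl]-3-[3-methoxy-4-(3-methylbut-2-en-1-yl)-5-(triisopropylsilyloxy)phenoxy]propan-2-ol | COc1cc(OC[C@H](O)Cc2ccc(O[Si](C(C)C)(C(C)C)C(C)C)c3C=CC(C)(C)Oc23)cc(O[Si](C(C)C)(C(C)C)C(C)C)c1CC=C(C)C | intermediate
22 | (R)-triflate of 21 | COc1cc(OC[C@H](OS(=O)(=O)C(F)(F)F)Cc2ccc(O[Si](C(C)C)(C(C)C)C(C)C)c3C=CC(C)(C)Oc23)cc(O[Si](C(C)C)(C(C)C)C(C)C)c1CC=C(C)C | intermediate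
23 | phenonium triflate: ring B as O-silylated spiro[2.5]octadienyl cation, cyclopropane CH (future C3) of (R) configuration bearing the CH2O–ring A arm, spiro carbon as either epimer | COc1cc(OC[C@@H]2CC23C=CC(=[O+][Si](C(C)C)(C(C)C)C(C)C)C4=C3OC(C)(C)C=C4)cc(O[Si](C(C)C)(C(C)C)C(C)C)c1CC=C(C)C.[O-]S(=O)(=O)C(F)(F)F | intermediate
24 | (3R)-3-[2,2-dimethyl-5-(triisopropylsilyloxy)-2H-chromen-8-yl]-5-methoxy-6-(3-methylbut-2-en-1-yl)-7-(triisopropylsilyloxy)chromane | COc1c(CC=C(C)C)c(O[Si](C(C)C)(C(C)C)C(C)C)cc2c1C[C@H](c1ccc(O[Si](C(C)C)(C(C)C)C(C)C)c3c1OC(C)(C)C=C3)CO2 | intermediate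
25 | (3R)-3-(5-hydroxy-2,2-dimethyl-2H-chromen-8-yl)-5-methoxy-6-(3-methylbut-2-en-1-yl)chroman-7-ol | COc1c(CC=C(C)C)c(O)cc2c1C[C@H](c1ccc(O)c3c1OC(C)(C)C=C3)CO2 | target

## Step count and risks

Total steps: 10. Longest linear sequence: 7 (steps 1, 2, 3, 4, 8, 9, 10).

**Step 9 (the new step).**
- Failure modes:
  - Closure at C8 instead of C4a.
  - Participation of the pyran oxygen of ring D instead of the ipso carbon.
  - Hydride shift to the ring B benzylic cation, which would give a 4-arylchromane.
- Fallback: known chemistry only and no rearrangement. It sets out from 9, with 18 as the ring B partner, and comes back at 24. Phenol 9 is alkylated with (S)-epichlorohydrin F1 (K2CO3, MeCN, 50 °C) to give the (R)-glycidyl ether F2. Its 6-endo epoxide–arene cyclisation (HFIP, rt) gives the (R)-chroman-3-ol F3. TsCl/pyridine converts this into the tosylate F4. Copper-catalysed SN2 cross-coupling with 18 (CuBr·SMe2, TMEDA, LiOMe, THF, 0 °C) then replaces the tosylate with inversion and gives 24.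

**Step 7.**
- Failure mode: the single ether oxygen may be too weak a directing group for clean C8 lithiation.
- Fallback: it sets out from 15 and comes back at 18. Electrophilic bromination (NBS, MeCN, −30 °C), steered by the TIPS group to the para position, gives the 8-bromochromene F5. Magnesium insertion (Mg, LiCl, THF) then gives 18, which continues as written.

**Step 3.**
- Failure mode: the telescoped dehydrogenation may strip silicon, or DDQ may attack the benzylic-allylic CH2 of the product.
- Fallback: it sets out from 4 and comes back at 7. LDA followed by PhSeCl (THF, −78 °C) gives the racemic alpha-phenylselanyl ketone F6. H2O2/pyridine (CH2Cl2, 0 °C) gives the selenoxide F7, which undergoes syn-elimination and tautomerises to 3-methoxy-2-(3-methylbut-2-en-1-yl)phenol F8. TIPSCl and imidazole in DMF then give 7.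

## Further compounds

F1 | step 9 | (S)-epichlorohydrin (bought) | ClC[C@@H]1CO1
F2 | step 9 | (R)-2-{[3-methoxy-4-(3-methylbut-2-en-1-yl)-5-(triisopropylsilyloxy)phenoxy]methyl}oxirane | COc1cc(OC[C@H]2CO2)cc(O[Si](C(C)C)(C(C)C)C(C)C)c1CC=C(C)C
F3 | step 9 | (R)-5-methoxy-6-(3-methylbut-2-en-1-yl)-7-(triisopropylsilyloxy)chroman-3-ol | COc1c(CC=C(C)C)c(O[Si](C(C)C)(C(C)C)C(C)C)cc2c1C[C@@H](O)CO2
F4 | step 9 | (R)-5-methoxy-6-(3-methylbut-2-en-1-yl)-7-(triisopropylsilyloxy)chroman-3-yl 4-methylbenzenesulfonate | COc1c(CC=C(C)C)c(O[Si](C(C)C)(C(C)C)C(C)C)cc2c1C[C@@H](OS(=O)(=O)c1ccc(C)cc1)CO2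
F5 | step 7 | [(8-bromo-2,2-dimethyl-2H-chromen-5-yl)oxy]triisopropylsilane | Brc1ccc(O[Si](C(C)C)(C(C)C)C(C)C)c2C=CC(C)(C)Oc12
F6 | step 3 | 3-methoxy-2-(3-methylbut-2-en-1-yl)-6-(phenylselanyl)cyclohex-2-en-1-one (racemic) | COC1=C(CC=C(C)C)C(=O)C([Se]c2ccccc2)CC1
F7 | step 3 | 3-methoxy-2-(3-methylbut-2-en-1-yl)-6-(phenylseleninyl)cyclohex-2-en-1-one | COC1=C(CC=C(C)C)C(=O)C([Se](=O)c2ccccc2)CC1
F8 | step 3 | 3-methoxy-2-(3-methylbut-2-en-1-yl)phenol | COc1cccc(O)c1CC=C(C)C
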